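The numbers are invented; no experiment stands behind them.

In a one-step world I could have read the E.J straight from the first equilibrium constant, but in these flasks E and J have a second way out, to G, and Q joins the two products for as long as it lasts.

all flasks: E 0.20 M; J 0.300 M; Q 0.74 mM; time 30 min
- violet: temperature 45 °C
- grey: at 45 °C until 10 min, from then on at 60 °C
- red: temperature 60 °C

    E + J ⇌ E.J (K1 = 2.0 L mol⁻¹, k1 = 0.45 L mol⁻¹ s⁻¹, Ea1 = 49.0 kJ mol⁻¹, ΔH1 = −19.0 kJ mol⁻¹)
    E + J ⇌ G (K2 = 8.5 L mol⁻¹, k2 = 0.016 L mol⁻¹ s⁻¹, Ea2 = 65.0 kJ mol⁻¹, ΔH2 = −30.0 kJ mol⁻¹)
    E.J + Q ⇌ G + Q, rate k3*[Q]*[E.J] forward; the back reaction follows from the equilibrium constant (k3 = 19 L mol⁻¹ s⁻¹, Ea3 = 53.0 kJ mol⁻¹)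
    E + Q → E.Q (k4 = 0.048 L mol⁻¹ s⁻¹, Ea4 = 63.0 kJ mol⁻¹)
    2 Q → Q2 (k5 = 11 L mol⁻¹ s⁻¹, Ea5 = 59.0 kJ mol⁻¹)
    (constants at 60 °C)

- a doubled species enters its step squared and goes two at a time
- the list of constants is for 60 °C, to be carried to other temperatures by the activation energies and enthalpies

- which flask leads in amount of E.J, in percent of the E charged ("all alike" within 1.5 percentage points) (violet / grey / red / all alike)
- how much E.J is there at the end, in percent of the E charged: violet
- how much E.J is there at the end, in percent of the E charged: grey
- how much E.J is there at the end, in percent of the E charged: red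

I began with the rates in red. At the start of red, E goes to G at 0.036 of the forward rate at which it goes to E.J, so E.J forms first. In red, Q then drains E.J into G with a starting forward half-life of 49.3 s, but pairing by itself halves Q in 61.4 s, and the drain slows with it. The direct road to G remains in red, and J gives E a starting forward half-life on it of 2.41 min. That is shorter than the 30 min of the run, and shorter than grey's 20.0 min at 60 °C, so I estimated that the slowing of Q would cost red and grey little at the end.

So I followed one reacted molecule of E. I call the rest share the chance that it is found as E.J once both roads balance, K1 over K1 plus K2: 19.0%. This is thermodynamic control, and J does not enter the share. The sum of the constants, 10.5 L mol⁻¹, gives the conversion at rest, 64.3%, so I expected 12.2% E.J in red and grey. At 45 °C the share is 16.3% and the conversion 72.4%, which gives 11.8% for violet at rest. I could not reckon by hand how near to that figure violet would stand at the end.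

The forecast said all alike, with 13.1% for violet, 12.2% for grey and 12.2% for red, holding that “grey and red both reach” the overall equilibrium while violet is “still slightly short of it”. My figures for grey and red are the same, and for violet at the end it gave a number where I had only the figure at rest.

The simulation gave all alike: violet 13.1%, grey 12.2%, red 12.2%.

Red's E.J had come to rest by the end: ten times the time left it at 12.2%, and grey's stood at 12.2%. Violet had not. Of its reacted E, 18.6% was still E.J against a rest share of 16.3%, and ten times the time brought E.J down to 11.8%, while G rose from 57.2% to 60.5%. So violet's E.J at the end stood 1.3 percentage points above its level at ten times the time.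

For a neighbour of red with 1.2 M of J, the same share and 91.4% conversion gave 17.4% E.J. The simulation gave 17.4%, with 8.6% of the E left free.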